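Ring A is disconnected through C8–C8a and, further back, through C4a–C5, to a squarate unit and a preformed 2-aryl-3-methoxy-4-pyranone (ring C). One thermal operation then turns a 4-hydroxy-4-pyranonylcyclobutenone into the 5,8-dihydroxy-6,7-dialkoxyflavone: four-electron ring opening to a dienylketene, six-electron closure onto the pyranone C–H carbon, and enolisation. The step exploits the four contiguous oxygen-bearing carbons C5, C6, C7 and C8 of ring A, which map onto the four oxygenated carbons of squaric acid, and the single C–H position of ring C that becomes C8a. The precursor is racemic 2,3-bis(benzyloxy)-4-hydroxycyclobut-2-enone carrying the 6-(4-benzyloxyphenyl)-5-methoxy-4-oxopyran-3-yl group at C4.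

Key step: step 7

Remark: the target is achiral; the only stereocentre that is isolated on the route, the carbinol carbon of the cyclobutenone precursor, is carried as the racemate and is erased by the ring expansion.

Step 1
Reactants: 1 squaric acid; 2 benzyl alcohol
Product: 3 3,4-bis(benzyloxy)cyclobut-3-ene-1,2-dione (dibenzyl squarate)
Conditions: BnOH (4 equiv), toluene, reflux, Dean–Stark trap
Reagents that add atoms: benzyl alcohol (second equivalent), OCc1ccccc1
Why: Fischer-type double esterification of the strongly acidic vinylogous diacid, which catalyses its own esterification while water is removed azeotropically as in the usual preparation of dialkyl squarates; two molecules of benzyl alcohol are taken up, one as reactant 2 and the second as the reagent entered above.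

Step 2
Reactants: 4 pyromeconic acid (3-hydroxy-4H-pyran-4-one)
Product: 5 3-hydroxy-2-iodo-4H-pyran-4-one
Conditions: NIS (1.05 equiv), DMF, 0 °C to rt
Reagents that add atoms: N-iodosuccinimide, O=C1CCC(=O)N1I
Why: Electrophilic iodination of the enolic 3-hydroxy-4-pyranone should occur at C2, the enol carbon ortho to the hydroxyl, which is the position that halogenation, Mannich and hydroxymethylation reactions of this ring system take.

Step 3
Reactants: 5 3-hydroxy-2-iodo-4H-pyran-4-one
Product: 6 2-iodo-3-methoxy-4H-pyran-4-one
Conditions: MeI (1.5 equiv), K2CO3, acetone, 40 °C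
Reagents that add atoms: iodomethane, IC
Why: Williamson O-methylation of the acidic enolic hydroxyl, standard for 3-hydroxy-4-pyranones, installs the later 3-OMe group and removes the free OH before the palladium step.

Step 4
Reactants: 6 2-iodo-3-methoxy-4H-pyran-4-one; 7 4-benzyloxyphenylboronic acid
Product: 8 2-[4-(benzyloxy)phenyl]-3-methoxy-4H-pyran-4-one
Conditions: Pd(PPh3)4 (3 mol %), K2CO3, dioxane–H2O (4:1), 80 °C
Reagents that add atoms: none
Why: Suzuki–Miyaura coupling; the C2–iodine bond is a vinylogous acyl iodide and should undergo fast oxidative addition to zerovalent palladium.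

Step 5
Reactants: 8 2-[4-(benzyloxy)phenyl]-3-methoxy-4H-pyran-4-one
Product: 9 2-[4-(benzyloxy)phenyl]-5-iodo-3-methoxy-4H-pyran-4-one
Conditions: NIS (1.1 equiv), TFA (cat.), MeCN, rt to 50 °C
Reagents that add atoms: N-iodosuccinimide, O=C1CCC(=O)N1I
Why: Electrophilic iodination at C5, the alpha carbon of the vinylogous ester whose cationic intermediate is stabilised by the ring oxygen (the reactivity that gives 3-iodochromones and 3-iodoflavones), should outrun attack on the alkoxyphenyl ring, which is deactivated by conjugation with the pyranone.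

Step 6
Reactants: 9 2-[4-(benzyloxy)phenyl]-5-iodo-3-methoxy-4H-pyran-4-one; 3 dibenzyl squarate
Product: 11 2,3-bis(benzyloxy)-4-hydroxy-4-[6-(4-benzyloxyphenyl)-5-methoxy-4-oxo-4H-pyran-3-yl]cyclobut-2-en-1-one (racemic), via pyranonylmagnesium chloride 10 (not isolated)
Conditions: iPrMgCl·LiCl (1.05 equiv), THF, −40 °C; then added to 3 (1.2 equiv), THF, −78 to −30 °C; aq. NH4Cl
Reagents that add atoms: none
Why: Iodine–magnesium exchange on an alpha-iodo enone is fast at low temperature, and the resulting alkenyl Grignard reagent should add 1,2 to one of the two equivalent carbonyl groups of the symmetrical squarate, so that no regiochemical question arises and the new carbinol centre forms as a racemate.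

Step 7
Reactants: 11 2,3-bis(benzyloxy)-4-hydroxy-4-[6-(4-benzyloxyphenyl)-5-methoxy-4-oxo-4H-pyran-3-yl]cyclobut-2-en-1-one (racemic)
Product: 14 6,7-bis(benzyloxy)-2-[4-(benzyloxy)phenyl]-5,8-dihydroxy-3-methoxy-4H-chromen-4-one, via dienylketene 12 (not isolated), via bicyclic dienone 13 (not isolated)
Conditions: degassed toluene (0.02 M), 110 °C, Ar
Reagents that add atoms: none
Why: Heating should open the cyclobutenone between the carbonyl and carbinol carbons by conrotatory four-electron ring opening, the hydroxyl donor turning outward so that the pyranonyl group lies cis to the ketene in 12. The dienylketene then closes by thermal six-electron (disrotatory) electrocyclization between the ketene carbon and the pyranone C–H carbon next to the ring oxygen, which forms C8–C8a and the six-membered ring A as dienone 13; enolisation of 13 (C8a–H to O8) gives the aromatic hydroquinone 14. The closest known reaction type is the Moore rearrangement of 4-aryl-, 4-heteroaryl- and 4-alkenyl-4-hydroxycyclobutenones to hydroquinones, here with the C=C bond of a 4-pyranone as the unsaturated arm, which gives up no benzenoid aromaticity on closure. No stereocentre survives, because the carbinol carbon of 11 and C8a of 13 both become sp2. The step needs closure at carbon in preference to capture of the ketene by the hydroxyl (furanone formation), and closure at the right carbon; outward rotation of the hydroxyl holds it away from the ketene, and the only other neighbour of the attachment point is the C4 carbonyl carbon, which cannot take the new bond. High dilution and exclusion of oxygen are meant to suppress ketene oligomerisation and oxidation of 14 to the quinone.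

Step 8
Reactants: 14 6,7-bis(benzyloxy)-2-[4-(benzyloxy)phenyl]-5,8-dihydroxy-3-methoxy-4H-chromen-4-one
Product: 15 6,7-bis(benzyloxy)-2-[4-(benzyloxy)phenyl]-3,5,8-trimethoxy-4H-chromen-4-one
Conditions: MeI (6 equiv), K2CO3 (5 equiv), DMF, 50 °C, Ar
Reagents that add atoms: iodomethane (first equivalent), IC; iodomethane (second equivalent), IC
Why: Williamson methylation of both phenols, each taking up one molecule of iodomethane, with excess reagent and warming for the hydrogen-bonded 5-OH and an inert atmosphere to protect the hydroquinone until it is capped.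

Step 9
Reactants: 15 6,7-bis(benzyloxy)-2-[4-(benzyloxy)phenyl]-3,5,8-trimethoxy-4H-chromen-4-one
Product: 16 6,7-dihydroxy-2-(4-hydroxyphenyl)-3,5,8-trimethoxy-4H-chromen-4-one
Conditions: H2 (1 atm), Pd/C (10 %), THF–MeOH, rt
Reagents that add atoms: none
Why: Catalytic hydrogenolysis should cleave the three aryl benzyl ethers and leave the tetrasubstituted C2=C3 bond of the flavone, a vinylogous ester, untouched.

Step 10
Reactants: 16 6,7-dihydroxy-2-(4-hydroxyphenyl)-3,5,8-trimethoxy-4H-chromen-4-one
Product: 17 7-(benzyloxy)-2-[4-(benzyloxy)phenyl]-6-hydroxy-3,5,8-trimethoxy-4H-chromen-4-one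
Conditions: BnBr (2.05 equiv), K2CO3 (2.2 equiv), DMF, 0 °C to rt, Ar
Reagents that add atoms: benzyl bromide (first equivalent), BrCc1ccccc1; benzyl bromide (second equivalent), BrCc1ccccc1
Why: Site-selective Williamson benzylation taking up two molecules of benzyl bromide: 7-OH and 4'-OH are vinylogous acids conjugated with the C4 carbonyl and should be deprotonated and alkylated first, while 6-OH, meta to the carbonyl and flanked on both sides, should stay free with a limiting amount of reagent.

Step 11
Reactants: 17 7-(benzyloxy)-2-[4-(benzyloxy)phenyl]-6-hydroxy-3,5,8-trimethoxy-4H-chromen-4-one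
Product: 18 7-(benzyloxy)-2-[4-(benzyloxy)phenyl]-3,5,6,8-tetramethoxy-4H-chromen-4-one
Conditions: MeI (3 equiv), K2CO3, DMF, 40 °C
Reagents that add atoms: iodomethane, IC
Why: Williamson methylation of the single remaining phenol fixes the methyl group on O6.

Step 12
Reactants: 18 7-(benzyloxy)-2-[4-(benzyloxy)phenyl]-3,5,6,8-tetramethoxy-4H-chromen-4-one
Product: 19 7-hydroxy-2-(4-hydroxyphenyl)-3,5,6,8-tetramethoxy-4H-chromen-4-one (target)
Conditions: H2 (1 atm), Pd/C (10 %), EtOAc–MeOH, rt
Reagents that add atoms: none
Why: Hydrogenolysis of the two benzyl ethers should free 7-OH and 4'-OH and leave the four methyl ethers in place.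

Compound list
1 | squaric acid (3,4-dihydroxycyclobut-3-ene-1,2-dione) | O=C1C(O)=C(O)C1=O | starting material
2 | benzyl alcohol | OCc1ccccc1 | starting material
3 | 3,4-bis(benzyloxy)cyclobut-3-ene-1,2-dione (dibenzyl squarate) | O=C1C(=O)C(OCc2ccccc2)=C1OCc1ccccc1 | intermediate
4 | pyromeconic acid (3-hydroxy-4H-pyran-4-one) | O=c1ccocc1O | starting material
5 | 3-hydroxy-2-iodo-4H-pyran-4-one | O=c1ccoc(I)c1O | intermediate
6 | 2-iodo-3-methoxy-4H-pyran-4-one | COc1c(I)occc1=O | intermediate
7 | 4-benzyloxyphenylboronic acid | OB(O)c1ccc(OCc2ccccc2)cc1 | starting material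
8 | 2-[4-(benzyloxy)phenyl]-3-methoxy-4H-pyran-4-one | COc1c(-c2ccc(OCc3ccccc3)cc2)occc1=O | intermediate
9 | 2-[4-(benzyloxy)phenyl]-5-iodo-3-methoxy-4H-pyran-4-one | COc1c(-c2ccc(OCc3ccccc3)cc2)occ(I)c1=O | intermediate
10 | [6-(4-benzyloxyphenyl)-5-methoxy-4-oxo-4H-pyran-3-yl]magnesium chloride, as its LiCl complex (not isolated) | COc1c(-c2ccc(OCc3ccccc3)cc2)occ([Mg]Cl)c1=O | intermediate
11 | 2,3-bis(benzyloxy)-4-hydroxy-4-[6-(4-benzyloxyphenyl)-5-methoxy-4-oxo-4H-pyran-3-yl]cyclobut-2-en-1-one (racemic) | O=C1C(OCc2ccccc2)=C(OCc2ccccc2)C1(O)c1coc(-c2ccc(OCc3ccccc3)cc2)c(OC)c1=O | intermediate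
12 | (3Z)-2,3-bis(benzyloxy)-4-[6-(4-benzyloxyphenyl)-5-methoxy-4-oxo-4H-pyran-3-yl]-4-hydroxybuta-1,3-dien-1-one, dienylketene with the hydroxyl outside and the pyranonyl group cis to the ketene (not isolated) | O=C=C(OCc1ccccc1)/C(OCc1ccccc1)=C(/O)c1coc(-c2ccc(OCc3ccccc3)cc2)c(OC)c1=O | intermediate
13 | 6,7-bis(benzyloxy)-2-[4-(benzyloxy)phenyl]-5-hydroxy-3-methoxy-8aH-chromene-4,8-dione (racemic at C8a, not isolated) | O=C1C(OCc2ccccc2)=C(OCc2ccccc2)C(O)=C2C(=O)C(OC)=C(c3ccc(OCc4ccccc4)cc3)OC12 | intermediate
14 | 6,7-bis(benzyloxy)-2-[4-(benzyloxy)phenyl]-5,8-dihydroxy-3-methoxy-4H-chromen-4-one | Oc1c(OCc2ccccc2)c(OCc2ccccc2)c(O)c2oc(-c3ccc(OCc4ccccc4)cc3)c(OC)c(=O)c12 | intermediate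
15 | 6,7-bis(benzyloxy)-2-[4-(benzyloxy)phenyl]-3,5,8-trimethoxy-4H-chromen-4-one | COc1c(OCc2ccccc2)c(OCc2ccccc2)c(OC)c2oc(-c3ccc(OCc4ccccc4)cc3)c(OC)c(=O)c12 | intermediate
16 | 6,7-dihydroxy-2-(4-hydroxyphenyl)-3,5,8-trimethoxy-4H-chromen-4-one | COc1c(O)c(O)c(OC)c2oc(-c3ccc(O)cc3)c(OC)c(=O)c12 | intermediate
17 | 7-(benzyloxy)-2-[4-(benzyloxy)phenyl]-6-hydroxy-3,5,8-trimethoxy-4H-chromen-4-one | COc1c(O)c(OCc2ccccc2)c(OC)c2oc(-c3ccc(OCc4ccccc4)cc3)c(OC)c(=O)c12 | intermediate
18 | 7-(benzyloxy)-2-[4-(benzyloxy)phenyl]-3,5,6,8-tetramethoxy-4H-chromen-4-one | COc1c(OC)c(OCc2ccccc2)c(OC)c2oc(-c3ccc(OCc4ccccc4)cc3)c(OC)c(=O)c12 | intermediate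
19 | 7-hydroxy-2-(4-hydroxyphenyl)-3,5,6,8-tetramethoxy-4H-chromen-4-one (achiral) | COc1c(O)c(OC)c2oc(-c3ccc(O)cc3)c(OC)c(=O)c2c1OC | target

Total step count: 12 steps.
Longest linear sequence: 11 steps (4 to 19, steps 2 to 12); step 1 is a one-step branch that joins at step 6.

Steps most likely to fail

Step 7. The ketene may be captured by the carbinol oxygen to give a furanone, or may oligomerise if closure onto the electron-poor pyranone double bond is slow. The product hydroquinone may also be lost by oxidation. The fallback sets out from 11 and comes back at 14. The tertiary hydroxyl is silylated (TMSOTf, 2,6-lutidine, CH2Cl2, −78 °C) to 2,3-bis(benzyloxy)-4-[6-(4-benzyloxyphenyl)-5-methoxy-4-oxo-4H-pyran-3-yl]-4-(trimethylsilyloxy)cyclobut-2-en-1-one F1. Without an O–H group the ketene cannot lactonise, and silyloxy groups also rotate outward. Thermolysis of F1 in toluene should therefore give the hydroquinone monosilyl ether 6,7-bis(benzyloxy)-2-[4-(benzyloxy)phenyl]-8-hydroxy-3-methoxy-5-(trimethylsilyloxy)-4H-chromen-4-one F2, which is less prone to oxidation. Methanol with citric acid then removes the silyl group to give 14.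

Step 6. The metallated pyranone may decompose by opening of ring C, or the exchange reagent may add to the unsubstituted C6 position of the pyranone before the squarate is reached. The fallback sets out from 9 and comes back at 11. Zinc is inserted directly into the carbon–iodine bond (Zn dust, LiCl, THF, rt) to give [6-(4-benzyloxyphenyl)-5-methoxy-4-oxo-4H-pyran-3-yl]zinc iodide F3. This organozinc halide is thermally stable and too weakly basic to fragment, and no nucleophilic alkylmetal is present. Its 1,2-addition to 3 is then promoted by MgCl2 (Lewis-acid-accelerated addition of organozinc halides to ketones), followed by aqueous NH4Cl.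

Step 10. Site selectivity may be incomplete, with alkylation of O6 or benzylation of all three hydroxyls. The fallback sets out from 16 and comes back at 19, so steps 11 and 12 are not needed. Instead of protecting the acidic hydroxyls, 16 is converted into its trianion (NaH, 3.3 equiv, DMSO, rt) and treated with MeI (1.0 equiv). The 6-phenoxide is the only one not stabilised by conjugation with the C4 carbonyl, so it is the most nucleophilic and should be methylated first, as in the known alkylation of catechol dianions at the less acidic oxygen. No new compound is made on this way (F0).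

Further compounds
F1 | step 7 | 2,3-bis(benzyloxy)-4-[6-(4-benzyloxyphenyl)-5-methoxy-4-oxo-4H-pyran-3-yl]-4-(trimethylsilyloxy)cyclobut-2-en-1-one (racemic) | O=C1C(OCc2ccccc2)=C(OCc2ccccc2)C1(O[Si](C)(C)C)c1coc(-c2ccc(OCc3ccccc3)cc2)c(OC)c1=O
F2 | step 7 | 6,7-bis(benzyloxy)-2-[4-(benzyloxy)phenyl]-8-hydroxy-3-methoxy-5-(trimethylsilyloxy)-4H-chromen-4-one | C[Si](C)(C)Oc1c(OCc2ccccc2)c(OCc2ccccc2)c(O)c2oc(-c3ccc(OCc4ccccc4)cc3)c(OC)c(=O)c12
F3 | step 6 | [6-(4-benzyloxyphenyl)-5-methoxy-4-oxo-4H-pyran-3-yl]zinc iodide | COc1c(-c2ccc(OCc3ccccc3)cc2)occ([Zn]I)c1=O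
F0 | step 10 | none | none
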